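**Plan**

Ring labels: ring A is the catechol ring bearing the ether to ring B (para-phenylene); ring C is the catechol ring bearing the ether to ring D (meta-phenylene).
Enabling feature: the CH2–CH2 bridge from the para carbon of ring B to ring C can hold a carbonyl on the carbon bound to ring C. The other bridge carbon is then the methyl carbon of a ring C acetyl group, whose enolate can be bonded to an iodine-bearing para carbon of ring B.
Retrosynthesis, in order: (1) add back four O-methyl groups and the bridge C=O; (2) cut the C(ring B para)–CH2 bond, opening the 19-membered ring; (3) cut the ring A O–C(ring B) ether bond; (4) cut the ring D O–C(ring C) ether bond; (5) cut the ring A–ring D CH2–CH2 bridge as a C=C bond.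
Forward: Wittig olefination and hydrogenation join rings D and A, Ullmann etherification adds ring C, Chan–Lam coupling adds iodinated ring B, the photostimulated SRN1 reaction closes the only new ring, then deoxygenation and demethylation follow.
Stereochemistry: the target has no stereocentre; the stilbene geometry from the olefination is erased by hydrogenation.

Key step: step 10

Remark: acetovanillone, 3-benzyloxybenzyl alcohol, 3-hydroxy-4,5-dimethoxybenzaldehyde and 4-iodophenylboronic acid are taken as purchasable; the final bis-catechol is assumed to need work-up under argon.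

**Route**

Step 1
Reactants: 1 acetovanillone, 1-(4-hydroxy-3-methoxyphenyl)ethanone
Product: 2 1-(3-bromo-4-hydroxy-5-methoxyphenyl)ethanone
Conditions: Br2 (1.05 equiv), NaOAc, AcOH, rt
Reagents that add atoms: bromine, BrBr
Why: Electrophilic aromatic bromination: the free phenol directs bromine to its only open ortho position (the para position holds the acetyl group) much faster than the buffered medium allows enolisation and α-bromination of the ketone.

Step 2
Reactants: 2 1-(3-bromo-4-hydroxy-5-methoxyphenyl)ethanone
Product: 3 1-(3-bromo-4,5-dimethoxyphenyl)ethanone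
Conditions: MeI, K2CO3, DMF, rt
Reagents that add atoms: iodomethane, CI
Why: Williamson etherification: the acidic bromophenol is deprotonated by K2CO3 and methylated by MeI in an SN2 reaction, while the weakly acidic methyl ketone is not touched by carbonate at room temperature.

Step 3
Reactants: 4 3-benzyloxybenzyl alcohol
Product: 5 [3-(benzyloxy)benzyl]triphenylphosphonium bromide
Conditions: PPh3·HBr, MeCN, reflux
Reagents that add atoms: triphenylphosphine hydrobromide, Br.c1ccc(cc1)P(c1ccccc1)c1ccccc1
Why: Direct phosphonium salt formation from a benzylic alcohol: protonation by the hydrobromide turns the hydroxyl into a leaving group and PPh3 substitutes at the benzylic carbon, the aryl benzyl ether being stable to this mild acid.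

Step 4
Reactants: 6 3-hydroxy-4,5-dimethoxybenzaldehyde
Product: 7 3,4-dimethoxy-5-(methoxymethoxy)benzaldehyde
Conditions: MOMCl, iPr2NEt, CH2Cl2, 0 °C → rt
Reagents that add atoms: chloromethyl methyl ether, COCCl
Why: O-Alkylation of the phenol by the reactive α-chloro ether under amine base (MOM protection) gives an acetal that withstands the ylide, the hydrogenation and hot carbonate and is later removed by acid without harm to methyl or diaryl ethers.

Step 5
Reactants: 5 [3-(benzyloxy)benzyl]triphenylphosphonium bromide; 7 3,4-dimethoxy-5-(methoxymethoxy)benzaldehyde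
Product: 9 5-[2-[3-(benzyloxy)phenyl]ethenyl]-1,2-dimethoxy-3-(methoxymethoxy)benzene (E/Z mixture), via phosphorus ylide 8 (not isolated)
Conditions: KOtBu, THF, 0 °C; then 7, 0 °C → rt
Reagents that add atoms: none
Why: Wittig olefination of an aromatic aldehyde by a semi-stabilised benzylic ylide forms the C=C bond that becomes the ring A–ring D bridge, and the E/Z mixture is of no consequence because the double bond is saturated next.

Step 6
Reactants: 9 5-[2-[3-(benzyloxy)phenyl]ethenyl]-1,2-dimethoxy-3-(methoxymethoxy)benzene
Product: 10 3-[2-[3,4-dimethoxy-5-(methoxymethoxy)phenyl]ethyl]phenol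
Conditions: H2 (1 atm), 10% Pd/C, EtOAc–EtOH, rt
Reagents that add atoms: none
Why: Heterogeneous catalytic hydrogenation saturates the stilbene and hydrogenolyses the benzyl ether in one operation, freeing only the ring D phenol while the MOM acetal and the methyl ethers stay.

Step 7
Reactants: 10 3-[2-[3,4-dimethoxy-5-(methoxymethoxy)phenyl]ethyl]phenol; 3 1-(3-bromo-4,5-dimethoxyphenyl)ethanone
Product: 11 1-[3-[3-[2-[3,4-dimethoxy-5-(methoxymethoxy)phenyl]ethyl]phenoxy]-4,5-dimethoxyphenyl]ethanone
Conditions: CuI (10 mol %), N,N-dimethylglycine·HCl (30 mol %), Cs2CO3 (2 equiv), 1,4-dioxane, 100 °C, Ar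
Reagents that add atoms: none
Why: Ullmann diaryl ether synthesis with an amino acid ligand on copper: the ring D phenoxide replaces bromide on ring C through a copper-centred oxidative addition–reductive elimination cycle, at a temperature the MOM acetal tolerates and in a medium where carbonate enolises the methyl ketone only slightly.

Step 8
Reactants: 11 1-[3-[3-[2-[3,4-dimethoxy-5-(methoxymethoxy)phenyl]ethyl]phenoxy]-4,5-dimethoxyphenyl]ethanone
Product: 12 1-[3-[3-[2-(3-hydroxy-4,5-dimethoxyphenyl)ethyl]phenoxy]-4,5-dimethoxyphenyl]ethanone
Conditions: 3 M HCl, MeOH–THF, 50 °C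
Reagents that add atoms: none
Why: Acid-catalysed acetal exchange with methanol removes the MOM group as dimethoxymethane and frees the ring A phenol, any dimethyl ketal formed at the ketone being hydrolysed again by the water present.

Step 9
Reactants: 12 1-[3-[3-[2-(3-hydroxy-4,5-dimethoxyphenyl)ethyl]phenoxy]-4,5-dimethoxyphenyl]ethanone; 13 4-iodophenylboronic acid
Product: 14 1-[3-[3-[2-[3-(4-iodophenoxy)-4,5-dimethoxyphenyl]ethyl]phenoxy]-4,5-dimethoxyphenyl]ethanone
Conditions: Cu(OAc)2 (1 equiv), pyridine (5 equiv), 4 Å MS, CH2Cl2, O2 (balloon), rt
Reagents that add atoms: none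
Why: Chan–Lam oxidative C–O coupling: the phenoxide and the aryl group of the boronic acid meet on divalent copper and are joined by reductive elimination, O2 returning copper to the divalent state, and the room-temperature conditions leave the C–I bond and the ketone untouched.

Step 10
Reactants: 14 1-[3-[3-[2-[3-(4-iodophenoxy)-4,5-dimethoxyphenyl]ethyl]phenoxy]-4,5-dimethoxyphenyl]ethanone
Product: 17 macrocyclic deoxybenzoin tetramethyl ether (19-membered ring; C=O on the bridge carbon bound to ring C), via seco potassium enolate 15 (not isolated), via macrocyclic potassium enolate 16 (not isolated)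
Conditions: KOtBu (5 equiv), degassed DMSO (2 mM), hν (350 nm, Pyrex), 25 °C, Ar; then 1 M HCl, 0 °C
Reagents that add atoms: none
Why: Under irradiation the enolate 15 passes an electron into the C–I bond of ring B, the radical anion loses iodide, the aryl σ-radical at the para carbon of ring B bonds to the terminal enolate carbon, and the resulting aryl ketyl radical anion hands its electron to the next iodide, so a radical chain (SRN1) runs. The closest known reactions are the photostimulated arylation of acetophenone enolates by iodoarenes in DMSO and the intramolecular SRN1 closures of haloaryl ketone enolates, here extended to a large ring. The single new ring, the 19-membered macrocycle, closes end to end by intramolecular radical–nucleophile coupling that forms the C(ring B)–CH2 bond; no stereocentre arises. The coupling has to win over hydrogen abstraction from DMSO by the aryl radical and over chain-to-chain coupling: the four flat arene panels and two diaryl ether hinges restrict the seco chain, the 2 mM concentration disfavours oligomers, and the acetyl methyl group is the only acidic C–H site, so a single carbon nucleophile exists. The product is deprotonated at once to the stabilised enolate 16, a poor SRN1 nucleophile, which guards against a second arylation until the acid quench.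

Step 11
Reactants: 17 macrocyclic deoxybenzoin tetramethyl ether
Product: 18 macrocyclic bis(bibenzyl) tetramethyl ether
Conditions: Et3SiH (6 equiv), CF3CO2H, CH2Cl2, 0 °C → rt
Reagents that add atoms: none
Why: Ionic hydrogenation: the protonated aryl ketone takes hydride from Et3SiH, the carbinol ionises to a benzylic cation stabilised by the para methoxy group of ring C and takes a second hydride, while diaryl and methyl ethers are inert to CF3CO2H.

Step 12
Reactants: 18 macrocyclic bis(bibenzyl) tetramethyl ether
Product: 20 CNP0511668.0 (free bis-catechol macrocycle), via bis(bromodioxaborole) 19 (not isolated)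
Conditions: BBr3 (10 equiv), CH2Cl2, −78 °C → rt; then H2O, 0 °C, Ar
Reagents that add atoms: none
Why: Lewis acid ether cleavage: BBr3 complexes each methoxy oxygen and bromide removes the methyl group by SN2, each dimethoxyarene unit ending as a bromodioxaborole that water hydrolyses to the catechol, whereas the diaryl ether C–O bonds offer no sp3 carbon for attack and persist.

**Compound list**

1 | acetovanillone, 1-(4-hydroxy-3-methoxyphenyl)ethanone | CC(=O)c1ccc(O)c(OC)c1 | starting material
2 | 1-(3-bromo-4-hydroxy-5-methoxyphenyl)ethanone | CC(=O)c1cc(Br)c(O)c(OC)c1 | intermediate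
3 | 1-(3-bromo-4,5-dimethoxyphenyl)ethanone (ring C) | CC(=O)c1cc(Br)c(OC)c(OC)c1 | intermediate
4 | 3-benzyloxybenzyl alcohol (ring D) | OCc1cccc(OCc2ccccc2)c1 | starting material
5 | [3-(benzyloxy)benzyl]triphenylphosphonium bromide | [Br-].C(c1cccc(OCc2ccccc2)c1)[P+](c1ccccc1)(c1ccccc1)c1ccccc1 | intermediate
6 | 3-hydroxy-4,5-dimethoxybenzaldehyde (ring A) | COc1cc(C=O)cc(O)c1OC | starting material
7 | 3,4-dimethoxy-5-(methoxymethoxy)benzaldehyde | COCOc1cc(C=O)cc(OC)c1OC | intermediate
8 | [3-(benzyloxy)benzylidene]triphenylphosphorane (phosphorus ylide) | C(=P(c1ccccc1)(c1ccccc1)c1ccccc1)c1cccc(OCc2ccccc2)c1 | intermediate (not isolated)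
9 | 5-[2-[3-(benzyloxy)phenyl]ethenyl]-1,2-dimethoxy-3-(methoxymethoxy)benzene, E/Z mixture, geometry not specified | COCOc1cc(C=Cc2cccc(OCc3ccccc3)c2)cc(OC)c1OC | intermediate
10 | 3-[2-[3,4-dimethoxy-5-(methoxymethoxy)phenyl]ethyl]phenol | COCOc1cc(CCc2cccc(O)c2)cc(OC)c1OC | intermediate
11 | 1-[3-[3-[2-[3,4-dimethoxy-5-(methoxymethoxy)phenyl]ethyl]phenoxy]-4,5-dimethoxyphenyl]ethanone | CC(=O)c1cc(OC)c(OC)c(Oc2cccc(CCc3cc(OC)c(OC)c(OCOC)c3)c2)c1 | intermediate
12 | 1-[3-[3-[2-(3-hydroxy-4,5-dimethoxyphenyl)ethyl]phenoxy]-4,5-dimethoxyphenyl]ethanone | CC(=O)c1cc(OC)c(OC)c(Oc2cccc(CCc3cc(OC)c(OC)c(O)c3)c2)c1 | intermediate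
13 | 4-iodophenylboronic acid (ring B) | OB(O)c1ccc(I)cc1 | starting material
14 | 1-[3-[3-[2-[3-(4-iodophenoxy)-4,5-dimethoxyphenyl]ethyl]phenoxy]-4,5-dimethoxyphenyl]ethanone (seco iodo ketone) | CC(=O)c1cc(OC)c(OC)c(Oc2cccc(CCc3cc(OC)c(OC)c(Oc4ccc(I)cc4)c3)c2)c1 | intermediate
15 | potassium enolate of 14 (seco potassium enolate) | [K+].[O-]C(=C)c1cc(OC)c(OC)c(Oc2cccc(CCc3cc(OC)c(OC)c(Oc4ccc(I)cc4)c3)c2)c1 | intermediate (not isolated)
16 | potassium enolate of 17 (macrocyclic potassium enolate, enolate geometry not defined) | COc1cc2cc(c1OC)Oc1ccc(cc1)C=C([O-])c1cc(OC)c(OC)c(c1)Oc1cccc(c1)CC2.[K+] | intermediate (not isolated)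
17 | macrocyclic deoxybenzoin tetramethyl ether, 19-membered ring, C=O on the bridge carbon bound to ring C and CH2 bound to ring B | COc1cc2cc(c1OC)Oc1ccc(cc1)CC(=O)c1cc(OC)c(OC)c(c1)Oc1cccc(c1)CC2 | intermediate
18 | macrocyclic bis(bibenzyl) tetramethyl ether | COc1cc2cc(c1OC)Oc1ccc(cc1)CCc1cc(OC)c(OC)c(c1)Oc1cccc(c1)CC2 | intermediate
19 | bis(2-bromo-1,3,2-benzodioxaborole) formed on rings A and C of the macrocycle | BrB1Oc2cc3cc(c2O1)Oc1ccc(cc1)CCc1cc2OB(Br)Oc2c(c1)Oc1cccc(c1)CC3 | intermediate (not isolated)
20 | CNP0511668.0, macrocyclic bis(bibenzyl) with two catechol rings (A, C) and two diaryl ether bridges, no stereocentre | Oc1cc2cc(c1O)Oc1ccc(cc1)CCc1cc(O)c(O)c(c1)Oc1cccc(c1)CC2 | target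

**Count and risks**

Total step count: 12. Longest linear sequence: 9 steps (step 3 or step 4, then steps 5 to 12).

The three steps most likely to fail:

Step 10. The ring B aryl radical may take hydrogen from DMSO, or couple with the enolate of a second chain, faster than the two ends of the seco chain meet, so that deiodination or oligomerisation outruns ring closure; photoinitiation may also stall. A first remedy inside the step would be perdeuterated DMSO, which slows hydrogen transfer from the solvent. The fallback sets out from 14 and makes the same bond without a free radical, by palladium-catalysed intramolecular α-arylation of the methyl ketone. Slow addition of 14 to Pd2(dba)3, Xantphos and NaOtBu in toluene at 80 °C (oxidative addition of the C–I bond to zerovalent palladium, enolate binding, reductive elimination) should give 17 directly, where the route continues. No new compound arises on this way (F0).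

Step 7. Oxidative addition of copper into the bromide flanked by a methoxy group may be slow, and during the long heating the carbonate base may let the methyl ketone condense with itself. The fallback sets out from 3 and 10. The ketone of 3 is masked with ethylene glycol (TsOH, toluene, Dean–Stark) as 2-(3-bromo-4,5-dimethoxyphenyl)-2-methyl-1,3-dioxolane F1. F1 and phenol 10 are then joined by palladium-catalysed C–O coupling (Pd(OAc)2, tBuXPhos, K3PO4, toluene, 100 °C) to the dioxolane-protected diaryl ether 2-[3-[3-[2-[3,4-dimethoxy-5-(methoxymethoxy)phenyl]ethyl]phenoxy]-4,5-dimethoxyphenyl]-2-methyl-1,3-dioxolane F2. Treatment with 3 M HCl in MeOH–THF at 50 °C removes the dioxolane and the MOM group together, and the route is rejoined at phenol 12.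

Step 9. The phenol flanked by a methoxy group may bind copper slowly while the boronic acid is lost to protodeboronation and oxidative homocoupling, so that conversion stalls. The fallback sets out from 12 and uses Ullmann etherification with a fivefold excess of 1,4-diiodobenzene (CuI, picolinic acid, K3PO4, DMSO, 80 °C). The excess makes single substitution statistically dominant, the unreacted diiodide is recovered, and the product is 14 itself, where the route continues. No new compound arises on this way (F0).

Further compounds
F0 | step 10 | none | none
F1 | step 7 | 2-(3-bromo-4,5-dimethoxyphenyl)-2-methyl-1,3-dioxolane | CC1(OCCO1)c1cc(Br)c(OC)c(OC)c1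
F2 | step 7 | 2-[3-[3-[2-[3,4-dimethoxy-5-(methoxymethoxy)phenyl]ethyl]phenoxy]-4,5-dimethoxyphenyl]-2-methyl-1,3-dioxolane | CC1(OCCO1)c1cc(OC)c(OC)c(Oc2cccc(CCc3cc(OC)c(OC)c(OCOC)c3)c2)c1
F0 | step 9 | none | none
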